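The numbers in the tables were generated by integration for substances that don't exist.

Thursday's run and Tuesday's were where I started, with Sunday's beside them.

the same everywhere: free catalyst 0.80 mM

| run | substrate | added ligand | remark |
|---|---|---|---|
| Thursday's | 0.20 M | 0.96 mM | run made earlier |
| Tuesday's | 0.30 M | 0.96 mM | run made earlier |
| Sunday's | 0.40 M | 1.9 mM | run made earlier |
| flask | 0.40 M | 0.96 mM |  |

- Thursday's (time / h: product / %): 0.833: 2.5; 2.00: 7.0; 4.00: 13.7; 6.00: 20.4
- Tuesday's (time / h: product / %): 0.833: 3.5; 2.00: 7.1; 4.00: 13.2; 6.00: 19.4
- Sunday's (time / h: product / %): 1.50: 3.1; 3.00: 6.4; 5.00: 10.8; 6.00: 12.1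

(readings scatter by 0.3 percentage points)

- what was read earlier has a scatter of 0.3 percentage points, one standard deviation
- candidate steps: free catalyst + added ligand <-> idle complex; catalyst intermediate <-> free catalyst + product; substrate + free catalyst <-> catalyst intermediate
- no earlier run changes the charge of free catalyst; that part of a forecast is a guess

- apparent order in free catalyst when 5.0 % of the substrate are converted (percent change of the rate of making product for one percent more free catalyst charged)

First I asked what rate the flask should show at its own ligand charge. The mean rates up to the last reading were 6.80 mM h⁻¹ on Thursday and 9.70 mM h⁻¹ on Tuesday, a substrate order of 0.876. Carried to c(substrate) = 0.40 M, that gave me 12.5 mM h⁻¹ for the flask.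

Next I asked what ligand costs. Sunday's run, at the flask's c(substrate) with about twice the ligand, read 8.07 mM h⁻¹, less than that. So I defined the ligand sensitivity, the percent fall of the rate for one percent more added ligand: 0.639, a reading that carries the scatter.

Then I asked what this says about catalyst. With tight binding and added ligand above free catalyst in the charge, 0.96 mM against 0.80 mM, free catalyst follows the ratio of the two charges, so scaling both leaves the rate unchanged, and the order in free catalyst equals the sensitivity, 0.639. With weak binding, scaling both scales the rate by the same factor, and the order is one plus the sensitivity, 1.64. I committed to that window.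

The forecast gave 1.3, from 1 to 1.8, arguing that "extra catalyst outruns the ligand"; its high end lies above my ceiling.

The flask gave 1.2.

    free catalyst + added ligand ⇌ idle complex, settled at all times (K = 1700 M⁻¹)
    catalyst intermediate ⇌ free catalyst + product (K = 4.10 M, k = 2.80 min⁻¹)
    substrate + free catalyst ⇌ catalyst intermediate (K = 1.40 M⁻¹, k = 2.80 M⁻¹ min⁻¹)

That order less the ligand sensitivity left 0.568 as the exponent for scaling both charges, between zero for tight binding and one for weak binding, so the flask stood inside the window. After 5.00 h, free catalyst entered the intermediate at 67 h⁻¹ with c(substrate) as charged, while the intermediate gave product at 170 h⁻¹, faster, and the flask held 9.26 % of its catalyst as intermediate against 45.1 % free and 45.6 % as idle complex, the off-cycle form.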